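A one-step world bends target smoothly towards the whole charge of starting material. The autumn run instead reads 59.6 % at 25.0 min and 59.9 % at 80.0 min, with 17.8 % of starting material still present.

all flasks: starting material 0.86 M (fed, over 12 min); reagent 0.516 M
- spring: free catalyst 8.5 mM; run made earlier; the fed solution adds 0.25 times the starting volume
- autumn: free catalyst 34 mM; run made earlier; the fed solution adds 0.25 times the starting volume
- flask: free catalyst 17 mM; the fed solution adds 0.25 times the starting volume; time 1.5 h

| run | time / min | target / % | self-condensation product / % | starting material / % |
|---|---|---|---|---|
| spring | 6.00 | 2.1 | 0.8 | 45.7 |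
| spring | 10.0 | 7.0 | 5.3 | 72.2 |
| spring | 15.0 | 11.7 | 12.3 | 75.6 |
| spring | 25.0 | 20.0 | 23.4 | 56.8 |
| spring | 40.0 | 30.8 | 31.1 | 38.2 |
| spring | 80.0 | 46.5 | 37.6 | 14.8 |
| autumn | 12.0 | 28.8 | 5.5 | 65.0 |
| autumn | 25.0 | 59.6 | 12.3 | 26.7 |
| autumn | 40.0 | 58.9 | 13.8 | 23.2 |
| autumn | 50.0 | 61.1 | 13.8 | 21.0 |
| autumn | 60.0 | 59.8 | 16.4 | 19.0 |
| autumn | 80.0 | 59.9 | 17.5 | 17.8 |

(readings scatter by 0.5 percentage points)

- percent here means starting material units held: one self-condensation product counts as two
- amounts are per litre of the starting volume; all of the dose is in the solution fed
- percentages count the whole charge, also what has not yet gone in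

- concentration of target at 1.5 h, in M
- concentration of self-condensation product at 1.5 h, in M
- concentration of starting material at 1.5 h, in M

We draw the target curve for the flask by taking target's pace as proportional to the catalyst charged. Scaling the autumn reading at the end of the feed gives 14.4 % at 12 min. From there the spring rise between 15.0 min and 25.0 min, scaled the same way, gives a straight climb of 17 percentage points per 10.0 min.

The level it runs into is reagent charged over starting material charged, 60.0 %, and the autumn plateau sits there, so we treat reagent as the limiting reagent, one per target. The climb meets that level at a knee near 39.5 min, earlier than 1.5 h. The feed has ended by then too, so the liquid has grown by the feed volume. Our reckoning is therefore the reagent ceiling, 0.413 M of target, which is the reagent charged divided by the final volume in starting volumes.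

The forecast, made from the same runs, gives 0.51 M, 0.106 M and 0.12 M for target, self-condensation product and starting material, stating “Concentrations are per starting litre”, and its target stands above our ceiling.

The flask gives 0.413 M of target, 0.0875 M of self-condensation product and 0.0867 M of starting material.

    starting material + free catalyst → catalyst intermediate A (k = 2.80 M⁻¹ min⁻¹)
    reagent + catalyst intermediate A → catalyst intermediate B (k = 390 M⁻¹ min⁻¹)
    catalyst intermediate B → free catalyst + target (k = 3.60 min⁻¹)
    2 starting material → self-condensation product (k = 0.0180 M⁻¹ min⁻¹)

In this flask, reagent's half-life by its step with catalyst intermediate A is 0.22 h at 0.339 h, short against 1.5 h. At 1.50 h this flask holds reagent at 0 % of its own charge and target at 60.0 % of the starting material charged, which is 0.413 M against the ceiling of 0.413 M. The same flask with 0.21 M of reagent has a ceiling of 0.168 M, and it gives 0.168 M of target.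

The numbers in the tables stem from a simulated flask with made-up constants; the scatter is artificial.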